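**Retrosynthetic overview**
1. Target ⇒ carbonyl methylenation (C5=CH2) of the ten-membered 10-oxo dienoate.
2. Ten-membered ring ⇒ two-carbon ring expansion of a cis-cyclooct-2-enone. Methyl propiolate supplies C3–C4; bonds C2–C3 and C4–C5 are made and C2–C5 is cut (polar cyclobutene annulation, then Grob fragmentation).
3. Cyclooctenone ⇒ ring-closing metathesis of an allyl/vinyl ketone diene; vinyl ketone ⇒ alkylzinc iodide + 3-chloropropanoyl chloride.
4. Side chain ⇒ (R)-2-methylbutanoic acid + carbinol from catalytic asymmetric 3-furyl addition to a one-carbon-homologated aldehyde.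
5. C8/C9 ⇒ asymmetric methyl conjugate addition to 5,6-dihydropyran-2-one, then allylation and methylation of the lactone enolate. Ring order: six-membered lactone template (later opened) → eight-membered carbocycle → bicyclo[6.2.0]decene → ten-membered ring.

Assumption: each chiral ligand is used as the enantiomer that gives the drawn configuration. Atoms carry clerodane labels: ring C1–C10 with C4 bearing CO2Me, C5 the methylidene carbon, C8 CHMe and C9 quaternary; side chain C11–C12.

Step 1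
Reactants: 1 5,6-dihydro-2H-pyran-2-one
Product: 2 (4R)-4-methyloxan-2-one
Conditions: MeMgBr (1.2 equiv), CuBr·SMe2 (5 mol %), chiral ferrocenyl diphosphine of the reversed Josiphos type (6 mol %), tBuOMe, −72 °C; H2O
Reagents that add atoms: methylmagnesium bromide C[Mg]Br
Why: Copper-catalysed asymmetric conjugate addition of a Grignard reagent, in which the chiral diphosphine–copper complex delivers methyl to one face of the ring-locked unsaturated lactone and so sets C8 as R.

Step 2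
Reactants: 2 (4R)-4-methyloxan-2-one; 3 allyl bromide
Product: 5 (3R,4R)-3,4-dimethyl-3-(prop-2-en-1-yl)oxan-2-one, via monoallyl lactone 4 (not isolated)
Conditions: LiN(iPr)2 (1.05 equiv), THF, −78 °C; 3 (1.0 equiv), −78 → −30 °C; LiN(iPr)2 (1.2 equiv), −78 °C; MeI (3 equiv), DMPU, −78 → −20 °C
Reagents that add atoms: iodomethane CI
Why: Two successive lactone enolate alkylations, in which the first stereocentre is erased on re-enolisation and MeI then enters the half-chair enolate anti to the neighbouring C8 methyl, setting quaternary C9 (new methyl trans, allyl cis to the C8 methyl).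

Step 3
Reactants: 5 (3R,4R)-3,4-dimethyl-3-(prop-2-en-1-yl)oxan-2-one
Product: 6 (3R,4R)-3,4-dimethyl-3-(prop-2-en-1-yl)oxan-2-ol (anomer mixture)
Conditions: iBu2AlH (1.1 equiv), CH2Cl2, −78 °C; aq. potassium sodium tartrate
Reagents that add atoms: none
Why: Partial lactone reduction stops at the tetrahedral aluminium lactolate at −78 °C because the neopentyl carbonyl is hindered, and it touches no stereocentre.

Step 4
Reactants: 6 (3R,4R)-3,4-dimethyl-3-(prop-2-en-1-yl)oxan-2-ol
Product: 8 (3S,4R)-6-hydroxy-3,4-dimethyl-3-(prop-2-en-1-yl)hexanal, via enol ether 7 (not isolated)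
Conditions: [Ph3PCH2OMe]Cl (3 equiv), KN(SiMe3)2 (3 equiv), THF, 0 → 23 °C; then 2 M HCl, THF, 23 °C
Reagents that add atoms: (methoxymethyl)triphenylphosphonium chloride COC[P+](c1ccccc1)(c1ccccc1)c1ccccc1.[Cl-]; water O
Why: Wittig methoxymethylenation of the open hydroxy aldehyde form of the lactol, followed by enol ether hydrolysis, adds the single carbon C12 and leaves C8 and C9 untouched.

Step 5
Reactants: 8 (3S,4R)-6-hydroxy-3,4-dimethyl-3-(prop-2-en-1-yl)hexanal
Product: 9 (3S,4R)-6-iodo-3,4-dimethyl-3-(prop-2-en-1-yl)hexanal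
Conditions: I2, PPh3, imidazole, CH2Cl2, 0 °C
Reagents that add atoms: iodine II
Why: Appel-type iodination displaces the oxyphosphonium salt of the primary alcohol by SN2, and the aldehyde is inert under these neutral conditions.

Step 6
Reactants: 9 (3S,4R)-6-iodo-3,4-dimethyl-3-(prop-2-en-1-yl)hexanal; 10 3-bromofuran
Product: 13 (1R,3S,4R)-1-(furan-3-yl)-6-iodo-3,4-dimethyl-3-(prop-2-en-1-yl)hexan-1-ol, via 3-furyllithium 11 (not isolated), via furyltitanium triisopropoxide 12 (not isolated)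
Conditions: 10, nBuLi, Et2O, −78 °C; ClTi(OiPr)3, −78 °C; then 9, Ti(OiPr)4 (20 mol %), 3,3′-diphenyl-H8-BINOL (10 mol %), CH2Cl2, −40 → 0 °C; H2O
Reagents that add atoms: n-butyllithium [Li]CCCC (lithium in 11 only); chlorotitanium triisopropoxide CC(C)O[Ti](Cl)(OC(C)C)OC(C)C (in 12 only)
Why: Catalytic enantioselective aryl transfer from titanium, in which the non-basic furyltitanium reagent tolerates the alkyl iodide, adds to the Si face of the aldehyde under control of the BINOL-type titanium Lewis acid, and sets C12 as R.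

Step 7
Reactants: 13 (1R,3S,4R)-1-(furan-3-yl)-6-iodo-3,4-dimethyl-3-(prop-2-en-1-yl)hexan-1-ol; 14 (2R)-2-methylbutanoic acid
Product: 15 (1R,3S,4R)-1-(furan-3-yl)-6-iodo-3,4-dimethyl-3-(prop-2-en-1-yl)hexyl (2R)-2-methylbutanoate
Conditions: DCC (1.2 equiv), DMAP (10 mol %), CH2Cl2, 0 → 23 °C
Reagents that add atoms: none
Why: Steglich esterification acylates on oxygen, so C12 keeps its configuration, and at 0 °C the α-stereocentre brought in by the acid is not epimerised.

Step 8
Reactants: 15 (1R,3S,4R)-1-(furan-3-yl)-6-iodo-3,4-dimethyl-3-(prop-2-en-1-yl)hexyl (2R)-2-methylbutanoate; 16 3-chloropropanoyl chloride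
Product: 19 (1R,3S,4R)-1-(furan-3-yl)-3,4-dimethyl-7-oxo-3-(prop-2-en-1-yl)non-8-en-1-yl (2R)-2-methylbutanoate, via alkylzinc iodide 17 (not isolated), via chloro ketone 18 (not isolated)
Conditions: Zn dust, LiCl, THF, 40 °C; 16, Pd(PPh3)4 (3 mol %), 0 °C; then Et3N, 23 °C
Reagents that add atoms: zinc [Zn] (in 17 only)
Why: Knochel zinc insertion gives an ester-tolerant alkylzinc iodide, palladium-catalysed Negishi acylation stops at the ketone, and E1cB loss of HCl unveils the sensitive vinyl ketone only at the end.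

Step 9
Reactants: 19 (1R,3S,4R)-1-(furan-3-yl)-3,4-dimethyl-7-oxo-3-(prop-2-en-1-yl)non-8-en-1-yl (2R)-2-methylbutanoate
Product: 20 (1R)-2-[(1S,2R,6Z)-1,2-dimethyl-5-oxocyclooct-6-en-1-yl]-1-(furan-3-yl)ethyl (2R)-2-methylbutanoate
Conditions: second-generation Hoveyda–Grubbs catalyst (H2IMes)Cl2Ru(=CH-C6H4-2-OiPr) (5 mol %), toluene (1 mM), 80 °C
Reagents that add atoms: none
Why: Ring-closing metathesis pairs the reactive allyl group with the vinyl ketone, the vicinal quaternary and tertiary carbons favour folding (gem-dialkyl effect), and an eight-membered ring can hold only the cis alkene.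

Step 10
Reactants: 20 (1R)-2-[(1S,2R,6Z)-1,2-dimethyl-5-oxocyclooct-6-en-1-yl]-1-(furan-3-yl)ethyl (2R)-2-methylbutanoate; 21 methyl propiolate
Product: 26 methyl (1E,3Z,6S,7R)-6-{(2R)-2-(furan-3-yl)-2-[(2R)-2-methylbutanoyloxy]ethyl}-6,7-dimethyl-10-oxocyclodeca-1,3-diene-1-carboxylate, via thio silyl enol ether 22 (not isolated), via cyclobutene 23 (not isolated), via sulfonium triflate 24 (not isolated), via trans-diene 25 (not isolated)
Conditions: PhSSiMe3 (1.1 equiv), HNTf2 (5 mol %), CH2Cl2, −78 °C; 21 (1.5 equiv), −78 → −40 °C; MeOTf (1.2 equiv), 2,6-di-tert-butylpyridine, −40 → 0 °C; CsF, MeCN, −20 °C; aq. NaHCO3; crude in CH2Cl2, I2 (5 mol %), daylight, 23 °C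
Reagents that add atoms: (phenylsulfanyl)trimethylsilane C[Si](C)(C)Sc1ccccc1 (in 22–24 only); methyl trifluoromethanesulfonate COS(=O)(=O)C(F)(F)F (in 24 only)
Why: Proposed new method: silylium-catalysed 1,4-addition of PhSSiMe3 fixes the enol ether at C5=C2 and parks a latent leaving group on C1; C2 then attacks C3 of the silylium-activated propiolate (Mukaiyama–Michael), and the allenyl ketene acetal carbon C4 closes onto the C5 oxocarbenium ion (aldol), a stepwise polar (2+2) annulation giving the bicyclo[6.2.0]decene; S-methylation turns C1–S into a nucleofuge that cannot re-add, fluoride frees the C5 alkoxide, and the O–C5–C2–C1–S array fragments in Grob fashion, the cyclobutene strain release paying for the ten-membered ring; C3=C4 keeps the cis C2/C5 relation of the four-membered ring, while C1=C2 is expected to form trans first (anti-periplanar C5–C2/C1–S) and iodine is then expected to equilibrate it to the cis,cis-diene, which is assumed to be the less strained isomer; the closest known reaction types are the acid-catalysed (2+2) annulation of silyl enol ethers with propiolates, with two-carbon ring enlargement of the adducts, and the Grob/Wharton fragmentation.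

Step 11
Reactants: 26 methyl (1E,3Z,6S,7R)-6-{(2R)-2-(furan-3-yl)-2-[(2R)-2-methylbutanoyloxy]ethyl}-6,7-dimethyl-10-oxocyclodeca-1,3-diene-1-carboxylate
Product: 27 methyl (1E,3Z,6S,7R)-6-{(2R)-2-(furan-3-yl)-2-[(2R)-2-methylbutanoyloxy]ethyl}-6,7-dimethyl-10-methylidenecyclodeca-1,3-diene-1-carboxylate (CNP0305973.1)
Conditions: Cp2Ti(μ-Cl)(μ-CH2)AlMe2 (1.1 equiv), pyridine, THF–toluene, −40 → 0 °C
Reagents that add atoms: Tebbe reagent Cp2Ti(μ-Cl)(μ-CH2)AlMe2 C[Al](C)Cl.C=[Ti+2].[cH-]1cccc1.[cH-]1cccc1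
Why: Tebbe methylenation uses a non-basic titanium methylidene that reacts with the ketone much faster than with the two esters, so the acidic C6 and C10 hydrogens, the diene geometry and all four stereocentres are left alone.

**Compound list**
1 | 5,6-dihydro-2H-pyran-2-one | O=C1C=CCCO1 | starting material
2 | (4R)-4-methyloxan-2-one | O=C1OCC[C@@H](C)C1 | intermediate
3 | allyl bromide | C=CCBr | starting material
4 | (3S,4R)-4-methyl-3-(prop-2-en-1-yl)oxan-2-one (trans, not isolated) | O=C1OCC[C@@H](C)[C@@H]1CC=C | intermediate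
5 | (3R,4R)-3,4-dimethyl-3-(prop-2-en-1-yl)oxan-2-one | O=C1OCC[C@@H](C)[C@@]1(C)CC=C | intermediate
6 | (3R,4R)-3,4-dimethyl-3-(prop-2-en-1-yl)oxan-2-ol, anomer mixture | OC1OCC[C@@H](C)[C@@]1(C)CC=C | intermediate
7 | (3R,4R)-4-(2-methoxyethenyl)-3,4-dimethylhept-6-en-1-ol, E/Z mixture (not isolated) | OCC[C@@H](C)[C@](C)(C=COC)CC=C | intermediate
8 | (3S,4R)-6-hydroxy-3,4-dimethyl-3-(prop-2-en-1-yl)hexanal | OCC[C@@H](C)[C@](C)(CC=O)CC=C | intermediate
9 | (3S,4R)-6-iodo-3,4-dimethyl-3-(prop-2-en-1-yl)hexanal | ICC[C@@H](C)[C@](C)(CC=O)CC=C | intermediate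
10 | 3-bromofuran | Brc1ccoc1 | starting material
11 | 3-furyllithium (not isolated) | [Li]c1ccoc1 | intermediate
12 | (furan-3-yl)titanium triisopropoxide (not isolated) | CC(C)O[Ti](OC(C)C)(OC(C)C)c1ccoc1 | intermediate
13 | (1R,3S,4R)-1-(furan-3-yl)-6-iodo-3,4-dimethyl-3-(prop-2-en-1-yl)hexan-1-ol | ICC[C@@H](C)[C@](C)(C[C@@H](O)c1ccoc1)CC=C | intermediate
14 | (2R)-2-methylbutanoic acid | CC[C@@H](C)C(=O)O | starting material
15 | (1R,3S,4R)-1-(furan-3-yl)-6-iodo-3,4-dimethyl-3-(prop-2-en-1-yl)hexyl (2R)-2-methylbutanoate | ICC[C@@H](C)[C@](C)(C[C@@H](OC(=O)[C@H](C)CC)c1ccoc1)CC=C | intermediate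
16 | 3-chloropropanoyl chloride | ClCCC(=O)Cl | starting material
17 | alkylzinc iodide from 15 (C–I replaced by C–ZnI, stereocentres as in 15; not isolated) | I[Zn]CC[C@@H](C)[C@](C)(C[C@@H](OC(=O)[C@H](C)CC)c1ccoc1)CC=C | intermediate
18 | (1R,3S,4R)-9-chloro-1-(furan-3-yl)-3,4-dimethyl-7-oxo-3-(prop-2-en-1-yl)nonyl (2R)-2-methylbutanoate (not isolated) | ClCCC(=O)CC[C@@H](C)[C@](C)(C[C@@H](OC(=O)[C@H](C)CC)c1ccoc1)CC=C | intermediate
19 | (1R,3S,4R)-1-(furan-3-yl)-3,4-dimethyl-7-oxo-3-(prop-2-en-1-yl)non-8-en-1-yl (2R)-2-methylbutanoate | C=CC(=O)CC[C@@H](C)[C@](C)(C[C@@H](OC(=O)[C@H](C)CC)c1ccoc1)CC=C | intermediate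
20 | (1R)-2-[(1S,2R,6Z)-1,2-dimethyl-5-oxocyclooct-6-en-1-yl]-1-(furan-3-yl)ethyl (2R)-2-methylbutanoate | O=C1CC[C@@H](C)[C@](C)(C[C@@H](OC(=O)[C@H](C)CC)c2ccoc2)C/C=C\1 | intermediate
21 | methyl propiolate | C#CC(=O)OC | starting material
22 | 1,4-adduct of PhSSiMe3 to 20: C5(OSiMe3)=C2 enol ether with SPh on C1 (C1 epimers; C8, C9, C12 and acyl centre as in 20; not isolated) | C[Si](C)(C)OC=1CC[C@@H](C)[C@](C)(C[C@@H](OC(=O)[C@H](C)CC)c2ccoc2)CC(Sc2ccccc2)C=1 | intermediate
23 | methyl 1-(trimethylsilyloxy)-7-(phenylsulfanyl)bicyclo[6.2.0]dec-9-ene-10-carboxylate carrying the 4,5-dimethyl and 5-side-chain groups of 20 (old stereocentres as in 20; not isolated) | C[Si](C)(C)OC12CC[C@@H](C)[C@](C)(C[C@@H](OC(=O)[C@H](C)CC)c3ccoc3)CC(Sc3ccccc3)C1C=C2C(=O)OC | intermediate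
24 | S-methyl sulfonium triflate of 23 (not isolated) | C[Si](C)(C)OC12CC[C@@H](C)[C@](C)(C[C@@H](OC(=O)[C@H](C)CC)c3ccoc3)CC([S+](C)c3ccccc3)C1C=C2C(=O)OC.[O-]S(=O)(=O)C(F)(F)F | intermediate
25 | (1E,3E) isomer of 26, C1=C2 trans in the ring (not isolated) | O=C1CC[C@@H](C)[C@](C)(C[C@@H](OC(=O)[C@H](C)CC)c2ccoc2)C/C=C/C=C\1C(=O)OC | intermediate
26 | methyl (1E,3Z,6S,7R)-6-{(2R)-2-(furan-3-yl)-2-[(2R)-2-methylbutanoyloxy]ethyl}-6,7-dimethyl-10-oxocyclodeca-1,3-diene-1-carboxylate | O=C1CC[C@@H](C)[C@](C)(C[C@@H](OC(=O)[C@H](C)CC)c2ccoc2)C/C=C\C=C/1C(=O)OC | intermediate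
27 | methyl (1E,3Z,6S,7R)-6-{(2R)-2-(furan-3-yl)-2-[(2R)-2-methylbutanoyloxy]ethyl}-6,7-dimethyl-10-methylidenecyclodeca-1,3-diene-1-carboxylate | C=C1CC[C@@H](C)[C@](C)(C[C@@H](OC(=O)[C@H](C)CC)c2ccoc2)C/C=C\C=C/1C(=O)OC | target

**Step count**
Total step count: 11. Longest linear sequence: 11.

**Steps most likely to fail**

Step 10 (the new ring expansion).
- Risks: the sulfide or the furan may compete for the activated propiolate. The furylmethyl ester may ionise under silylium catalysis. The basic fluoride may deprotonate C10 of the product. The iodine equilibrium may not lie far enough on the cis,cis side.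
- Fallback with known chemistry, from 20 back to 26: 1,4-hydrosilylation (Et3SiH, RhCl(PPh3)3, benzene, 50 °C) gives the triethylsilyl enol ether F1. EtAlCl2-catalysed (2+2) annulation with 21 in CH2Cl2 at −78 °C gives the bicyclic cyclobutene F2. Bu4NF in THF opens it to the ring-enlarged 2-acyl enoate F3. Me3SiOTf/Et3N gives the extended silyl dienol ether F4. DDQ in CH2Cl2 then removes the C1/C2 hydrogens to give 26, with the same iodine equilibration.

Step 9 (eight-membered ring-closing metathesis on an electron-poor vinyl ketone).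
- Risks: dimerisation and catalyst decay.
- Fallback, from 19 back to 20: Luche reduction (NaBH4, CeCl3·7H2O, MeOH, −78 °C) gives the allylic alcohol F5. Its two unhindered, electron-rich alkenes are closed by the same ruthenium catalyst to the cyclooctenol F6. MnO2 in CH2Cl2 then oxidises F6 to 20.

Step 11 (methylenation of a hindered, cross-conjugated ketone next to an ester).
- Risks: slow reaction and attack on the esters.
- Fallback, from 26 back to 27: Me3SiCH2MgCl/CeCl3 in THF at −78 °C adds 1,2 to the ketone to give the β-hydroxysilane F7. HF·pyridine then effects Peterson elimination to 27.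

**Further compounds**
F1 | step 10 | (1R)-2-[(1S,2R)-1,2-dimethyl-5-(triethylsilyloxy)cyclooct-5-en-1-yl]-1-(furan-3-yl)ethyl (2R)-2-methylbutanoate | CC[Si](CC)(CC)OC=1CC[C@@H](C)[C@](C)(C[C@@H](OC(=O)[C@H](C)CC)c2ccoc2)CCC=1
F2 | step 10 | methyl 1-(triethylsilyloxy)bicyclo[6.2.0]dec-9-ene-10-carboxylate carrying the 4,5-dimethyl and 5-side-chain groups of 20 | CC[Si](CC)(CC)OC12CC[C@@H](C)[C@](C)(C[C@@H](OC(=O)[C@H](C)CC)c3ccoc3)CCC1C=C2C(=O)OC
F3 | step 10 | methyl (1E,6S,7R)-6-{(2R)-2-(furan-3-yl)-2-[(2R)-2-methylbutanoyloxy]ethyl}-6,7-dimethyl-10-oxocyclodec-1-ene-1-carboxylate | O=C1CC[C@@H](C)[C@](C)(C[C@@H](OC(=O)[C@H](C)CC)c2ccoc2)CCC\C=C/1C(=O)OC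
F4 | step 10 | extended trimethylsilyl dienol ether of F3 (C5(OSiMe3)=C4–C3=C2) | C[Si](C)(C)OC=1CC[C@@H](C)[C@](C)(C[C@@H](OC(=O)[C@H](C)CC)c2ccoc2)CCC=CC=1C(=O)OC
F5 | step 9 | (1R,3S,4R)-1-(furan-3-yl)-7-hydroxy-3,4-dimethyl-3-(prop-2-en-1-yl)non-8-en-1-yl (2R)-2-methylbutanoate (C7 epimers) | C=CC(O)CC[C@@H](C)[C@](C)(C[C@@H](OC(=O)[C@H](C)CC)c1ccoc1)CC=C
F6 | step 9 | (1R)-1-(furan-3-yl)-2-[(1S,2R,6Z)-5-hydroxy-1,2-dimethylcyclooct-6-en-1-yl]ethyl (2R)-2-methylbutanoate (carbinol epimers) | OC1CC[C@@H](C)[C@](C)(C[C@@H](OC(=O)[C@H](C)CC)c2ccoc2)C/C=C\1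
F7 | step 11 | 10-hydroxy-10-[(trimethylsilyl)methyl] adduct of 26 (C10 epimers of the ring numbering of 26) | C[Si](C)(C)CC1(O)CC[C@@H](C)[C@](C)(C[C@@H](OC(=O)[C@H](C)CC)c2ccoc2)C/C=C\C=C/1C(=O)OC
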